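**Plan**

1. Numbering follows the target skeleton: ring C6–C7–C8–C9–C10–C11; C7 carries the exocyclic C2 (with methyl C25 and aldehyde C1); C10 carries OH and a methyl; C11 is quaternary (methyl plus chain C12–C24); C6 carries H and the C5–C3 hydroxypropyl arm.
2. Retrosynthetic cuts: C13–C14 (B-alkyl Suzuki–Miyaura coupling of core 16 with iodide 28); the C2=C7 π bond (CO2 loss from a β-lactone); then ring bonds C7–C8 and C10–C11 together (methyl vinyl ketone plus open-chain keto ester 9); then C6–C7 (Johnson–Claisen) and C20–C21 (vinylogous aldol).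
3. Enabling feature: ring atoms C8–C9–C10(CH3)(OH) are methyl vinyl ketone used as a 1,3-bis-electrophile. Its partners are C7, made acidic by a temporary ester/ketone pair, and quaternary C11, whose vinyl neighbour C12=C13 is the trace of an allyl metal. The ester is later expelled as CO2 to form C2=C7.
4. Forward order: C6 centre on an open chain, then the six-membered ring in one operation, then the tetrasubstituted alkene, then the chain by sp3–sp2 coupling, then the enal by allylic oxidation.
5. Stereochemistry: C6 from a CBS reduction relayed by [3,3] chirality transfer; C10/C11 from a chair–chair allylchromium transition state under C6 control; C2=C7 geometry from chelation-controlled methyl addition plus stereospecific decarboxylation; C21 from a catalytic asymmetric vinylogous aldol; C22 from hydroxyl-directed epoxidation; chain E-alkenes from the aldol and carboalumination.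

Key step: step 7

Remark: TBS = tert-butyldimethylsilyl, TMS = trimethylsilyl; 9 and 11 are C7-epimer mixtures and 12–15 are drawn as one C7 epimer (the other should react alike and both converge on 16); 1 and 8 are taken as catalogue silyl ethers.

**Step 1**
Reactants: 1 4-(TBSO)butanal; 2 ethyl 2-(triphenylphosphoranylidene)propanoate
Product: 3 ethyl (E)-6-(TBSO)-2-methylhex-2-enoate
Conditions: CH2Cl2, 40 °C
Reagents that add atoms: none
Why: Wittig olefination with a stabilised ylide should give the trisubstituted (E)-enoate selectively, because the reversible oxaphosphetane pathway favours the isomer with ester and alkyl chain trans.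

**Step 2**
Reactants: 3 ethyl (E)-6-(TBSO)-2-methylhex-2-enoate
Product: 4 (E)-7-(TBSO)-1-chloro-3-methylhept-3-en-2-one
Conditions: ClCH2I, MeLi·LiBr, THF, −78 °C; aq NH4Cl
Reagents that add atoms: chloroiodomethane, ClCI
Why: Iodine–lithium exchange generates chloromethyllithium in the presence of the ester, and its tetrahedral adduct is stable at −78 °C and collapses to the chloromethyl ketone only on quenching (carbenoid homologation of an ester to an α-chloro ketone), so over-addition and 1,4-addition should not compete.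

**Step 3**
Reactants: 4 (E)-7-(TBSO)-1-chloro-3-methylhept-3-en-2-one
Product: 5 (S,E)-7-(TBSO)-1-chloro-3-methylhept-3-en-2-ol
Conditions: (S)-2-methyl-CBS-oxazaborolidine (10 mol%), BH3·SMe2, THF, −20 °C; MeOH
Reagents that add atoms: none
Why: Corey–Bakshi–Shibata reduction in which the α-branched alkenyl group acts as the large and CH2Cl as the small substituent, so the (S)-catalyst should deliver hydride to the face that gives the (S)-chlorohydrin (the sense known for chloromethyl ketones).

**Step 4**
Reactants: 5 (S,E)-7-(TBSO)-1-chloro-3-methylhept-3-en-2-ol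
Product: 6 ethyl (R,E)-3-[3-(TBSO)propyl]-6-chloro-4-methylhex-4-enoate
Conditions: MeC(OEt)3, EtCO2H (cat.), xylene, 135 °C, EtOH distilled off
Reagents that add atoms: triethyl orthoacetate, CC(OCC)(OCC)OCC
Why: Johnson–Claisen rearrangement through a chair transition state with the CH2Cl group equatorial, which should transfer the carbinol configuration to C6 (R), create the (E)-trisubstituted C11=C12 alkene and unveil the primary allylic chloride.

**Step 5**
Reactants: 6 ethyl (R,E)-3-[3-(TBSO)propyl]-6-chloro-4-methylhex-4-enoate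
Product: 7 allyl (R,E)-3-[3-(TBSO)propyl]-6-chloro-4-methylhex-4-enoate
Conditions: allyl alcohol, Ti(OEt)4 (10 mol%), 90 °C
Reagents that add atoms: allyl alcohol, C=CCO
Why: Titanate-catalysed transesterification exchanges ethyl for allyl so that the carboxyl group can later be released under neutral palladium conditions; no stereocentre is touched.

**Step 6**
Reactants: 7 allyl (R,E)-3-[3-(TBSO)propyl]-6-chloro-4-methylhex-4-enoate; 8 2-(TBSO)-N-methoxy-N-methylacetamide
Product: 9 allyl (3R,E)-2-[(TBSO)acetyl]-3-[3-(TBSO)propyl]-6-chloro-4-methylhex-4-enoate (both epimers at the acidic carbon, C7 of the target)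
Conditions: LDA, THF, −78 °C; then 8, −78 to −20 °C; aq NH4Cl
Reagents that add atoms: none
Why: Crossed Claisen acylation of the ester lithium enolate with a Weinreb amide, whose chelated tetrahedral intermediate prevents a second addition; the E alkene keeps the allylic chloride out of reach of the enolate and C6 is not enolisable.

**Step 7**
Reactants: 9 allyl (3R,E)-2-[(TBSO)acetyl]-3-[3-(TBSO)propyl]-6-chloro-4-methylhex-4-enoate; 10 methyl vinyl ketone
Product: 12 allyl 1-[(TBSO)acetyl]-2-[3-(TBSO)propyl]-3,4-dimethyl-4-(TMSO)-3-vinylcyclohexane-1-carboxylate (C6 side chain, C11 methyl and C10 oxygen on one ring face; vinyl and C10 methyl on the other), via triketo ester 11 (not isolated)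
Conditions: 10 (1.0 equiv), Cs2CO3 (5 mol%), THF, 0 °C to rt; then CrCl2 (4 equiv), lithium iodide (LiI, 0.2 equiv), TMSCl, DMF, 0 °C to rt
Reagents that add atoms: chlorotrimethylsilane, C[Si](C)(C)Cl
Why: Carbonate-catalysed Michael addition of the doubly activated C7–H of 9 to the β-carbon of 10 makes the C7–C8 bond and leaves the side-chain methyl ketone of 11; divalent chromium chloride CrCl2 (iodide-catalysed) then turns the allylic chloride into an allylchromium reagent whose γ-carbon C11 adds to the C10 carbonyl in a 6-exo-trig closure through a chromium-bridged Zimmerman–Traxler transition state, and TMSCl caps the chromium alkoxide. The closest known reaction types are the Michael addition of 2-substituted 1,3-dicarbonyl compounds to methyl vinyl ketone and the intramolecular Nozaki–Hiyama allylation of ketones by γ,γ-disubstituted allyl halides. C10 and C11 are set together in a trans-decalin-like chair–chair transition state in which the tether (C9 on the ketone, C6 on the allyl unit) is equatorial on the metallacycle and both methyl groups are axial, which places the oxygen trans to vinyl. The C6 centre selects the face because its silyloxypropyl chain stays equatorial on the forming carbocycle (an axial chain would be 1,3-diaxial to the C10 methyl), which puts it cis to the C10 oxygen and to the C11 methyl. The step needs C-alkylation and 1,4-addition in the first stage (soft stabilised enolate), no aldol closure of 11 (only catalytic mild base, then non-basic chromium), and γ-attack on the C10 ketone rather than the C2 ketone (C11 attacking C2 would form a four-membered ring), with the bulkier C6 substituent taking the E position of the equilibrating allylchromium. The quaternary C7 centre forms without control, which is harmless because step 10 destroys it.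

**Step 8**
Reactants: 12 allyl 1-[(TBSO)acetyl]-2-[3-(TBSO)propyl]-3,4-dimethyl-4-(TMSO)-3-vinylcyclohexane-1-carboxylate
Product: 13 allyl 1-[1-(TBSO)-2-hydroxypropan-2-yl]-2-[3-(TBSO)propyl]-3,4-dimethyl-4-(TMSO)-3-vinylcyclohexane-1-carboxylate (new methyl on the C8 side of the ketone/ester chelate)
Conditions: MeMgBr, MgBr2·OEt2, CH2Cl2/Et2O, −78 °C
Reagents that add atoms: methylmagnesium bromide, C[Mg]Br
Why: Chelation-controlled Grignard addition in which magnesium bridges the ketone and ester carbonyls, so that methyl attacks the ketone face on the C8 side (the other face is screened by the equatorial C6 side chain), which fixes the new carbinol centre relative to C7.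

**Step 9**
Reactants: 13 allyl 1-[1-(TBSO)-2-hydroxypropan-2-yl]-2-[3-(TBSO)propyl]-3,4-dimethyl-4-(TMSO)-3-vinylcyclohexane-1-carboxylate
Product: 14 1-[1-(TBSO)-2-hydroxypropan-2-yl]-2-[3-(TBSO)propyl]-3,4-dimethyl-4-(TMSO)-3-vinylcyclohexane-1-carboxylic acid
Conditions: Pd(PPh3)4 (5 mol%), morpholine, THF, rt
Reagents that add atoms: none
Why: Tsuji–Trost deallylation, in which zerovalent palladium ionises the allyl ester and morpholine traps the allyl group, frees the carboxylic acid without base and so without retro-aldol cleavage of the β-hydroxy acid.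

**Step 10**
Reactants: 14 1-[1-(TBSO)-2-hydroxypropan-2-yl]-2-[3-(TBSO)propyl]-3,4-dimethyl-4-(TMSO)-3-vinylcyclohexane-1-carboxylic acid
Product: 16 (Z)-1-[1-(TBSO)propan-2-ylidene]-2-[3-(TBSO)propyl]-3,4-dimethyl-4-(TMSO)-3-vinylcyclohexane (CH2OTBS cis to C6; ring centres as in the target), via spiro β-lactone 15 (not isolated)
Conditions: PhSO2Cl, pyridine, 0 °C to rt; then 2,4,6-collidine, 110 °C
Reagents that add atoms: none
Why: Sulfonyl chloride activation of the carboxyl lets the tertiary β-hydroxyl close a β-lactone with retention at both carbons, and thermal [2+2] cycloreversion then expels CO2 with syn stereospecificity, so the methyl placed on the C8 side in step 8 ends cis to C8 and the CH2OTBS group cis to C6 (the Z alkene of the target), while both C7 epimers converge.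

**Step 11**
Reactants: 17 ethyl 3-methylbut-2-enoate
Product: 18 tert-butyl[(1-ethoxy-3-methylbuta-1,3-dien-1-yl)oxy]dimethylsilane (ketene acetal geometry not defined)
Conditions: LDA, THF, −78 °C; TBSCl, DMPU
Reagents that add atoms: tert-butyldimethylsilyl chloride, CC(C)(C)[Si](C)(C)Cl
Why: Deprotonation of the γ-methyl group of the enoate by LDA and O-silylation of the extended enolate gives the silyl dienol ether (silyl ketene acetal formation).

**Step 12**
Reactants: 18 tert-butyl[(1-ethoxy-3-methylbuta-1,3-dien-1-yl)oxy]dimethylsilane; 19 3-methylbut-2-enal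
Product: 20 ethyl (S,E)-5-hydroxy-3,7-dimethylocta-2,6-dienoate
Conditions: SiCl4, (S,S)-binaphthyldiamine-derived bisphosphoramide (5 mol%), i-Pr2NEt (cat.), CH2Cl2, −78 °C; aq NaHCO3
Reagents that add atoms: none
Why: Catalytic enantioselective vinylogous Mukaiyama aldol addition in which the phosphoramide-bound silicon cation activates the enal and the dienolate attacks through its unhindered γ-carbon on the Si face (catalyst antipode chosen for this face), which should set (S)-C21 and leave the (E)-enoate.

**Step 13**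
Reactants: 20 ethyl (S,E)-5-hydroxy-3,7-dimethylocta-2,6-dienoate
Product: 21 ethyl (S,E)-5-(TBSO)-3,7-dimethylocta-2,6-dienoate
Conditions: TBSCl, imidazole, DMF, rt
Reagents that add atoms: tert-butyldimethylsilyl chloride, CC(C)(C)[Si](C)(C)Cl
Why: Standard silylation of the secondary allylic alcohol protects the C21 hydroxyl for the organometallic steps.

**Step 14**
Reactants: 21 ethyl (S,E)-5-(TBSO)-3,7-dimethylocta-2,6-dienoate
Product: 22 (S,E)-5-(TBSO)-3,7-dimethylocta-2,6-dien-1-ol
Conditions: DIBAL-H, CH2Cl2, −78 °C; Rochelle salt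
Reagents that add atoms: none
Why: DIBAL-H reduces the conjugated ester in a 1,2-fashion to the (E)-allylic alcohol at low temperature without touching the alkenes or the silyl ether.

**Step 15**
Reactants: 22 (S,E)-5-(TBSO)-3,7-dimethylocta-2,6-dien-1-ol
Product: 23 (S,E)-1-bromo-5-(TBSO)-3,7-dimethylocta-2,6-diene
Conditions: CBr4, PPh3, CH2Cl2, 0 °C
Reagents that add atoms: carbon tetrabromide, BrC(Br)(Br)Br
Why: Appel bromination converts the primary allylic alcohol into the bromide by SN2 displacement of the alkoxyphosphonium ion under neutral conditions, with retention of alkene geometry.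

**Step 16**
Reactants: 23 (S,E)-1-bromo-5-(TBSO)-3,7-dimethylocta-2,6-diene
Product: 24 (S,E)-8-(TBSO)-6,10-dimethylundeca-5,9-dien-1-yne
Conditions: propyne, n-BuLi (2 equiv), TMEDA, THF/hexane, −78 to 0 °C; then 23, −78 °C to rt; H2O
Reagents that add atoms: propyne, CC#C
Why: 1,3-Dilithiopropyne, formed in the flask, is alkylated at its propargylic carbon by the primary allylic bromide in an SN2 reaction and the remaining acetylide is protonated on quench, which gives the 1,5-enyne directly.

**Step 17**
Reactants: 24 (S,E)-8-(TBSO)-6,10-dimethylundeca-5,9-dien-1-yne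
Product: 26 (S,1E,5E)-8-(TBSO)-1-iodo-2,6,10-trimethylundeca-1,5,9-triene, via alkenylalane 25 (not isolated)
Conditions: Me3Al, Cp2ZrCl2 (25 mol%), CH2Cl2, 0 °C to rt; then I2, THF, −30 °C
Reagents that add atoms: trimethylaluminium, C[Al](C)C; iodine, II
Why: Zirconium-catalysed carboalumination (Negishi carboalumination) adds methyl and aluminium syn across the terminal alkyne with methyl on the internal carbon, and iodinolysis with retention then gives the (E)-vinyl iodide; the trisubstituted alkenes and the silyl ether are inert.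

**Step 18**
Reactants: 26 (S,1E,5E)-8-(TBSO)-1-iodo-2,6,10-trimethylundeca-1,5,9-triene
Product: 27 (S,6E,10E)-11-iodo-2,6,10-trimethylundeca-2,6,10-trien-4-ol
Conditions: TBAF, THF, 0 °C to rt
Reagents that add atoms: none
Why: Fluoride cleaves the TBS ether to release the C21 allylic alcohol needed as directing group.

**Step 19**
Reactants: 27 (S,6E,10E)-11-iodo-2,6,10-trimethylundeca-2,6,10-trien-4-ol
Product: 28 (1S,3E,7E)-1-[(2R)-3,3-dimethyloxiran-2-yl]-8-iodo-3,7-dimethylocta-3,7-dien-1-ol
Conditions: VO(acac)2 (5 mol%), t-BuOOH, CH2Cl2, 0 °C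
Reagents that add atoms: tert-butyl hydroperoxide, CC(C)(C)OO
Why: Vanadium-catalysed hydroxyl-directed epoxidation delivers oxygen only to the allylic alkene from the face of the bound alkoxide, and A(1,3) strain between the carbinol substituent and the cis-methyl group holds the carbinol hydrogen in the alkene plane, which should give the threo (21S,22R) epoxy alcohol; the homoallylic alkene reacts more slowly and the iodoalkene is deactivated.

**Step 20**
Reactants: 16 (Z)-1-[1-(TBSO)propan-2-ylidene]-2-[3-(TBSO)propyl]-3,4-dimethyl-4-(TMSO)-3-vinylcyclohexane; 28 (1S,3E,7E)-1-[(2R)-3,3-dimethyloxiran-2-yl]-8-iodo-3,7-dimethylocta-3,7-dien-1-ol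
Product: 30 fully assembled C30 skeleton with C1 and C3 as TBS ethers, C10 as TMS ether and C21 hydroxyl free, via alkylborane 29 (not isolated)
Conditions: 9-BBN, THF, rt; then aq Cs2CO3, 28, Pd(dppf)Cl2 (5 mol%), AsPh3, DMF, rt
Reagents that add atoms: none
Why: 9-BBN hydroborates only the monosubstituted vinyl group at its terminus, and the B-alkyl Suzuki–Miyaura coupling then joins C13 to the vinyl iodide with retention of the E geometry under mild aqueous base that the epoxy alcohol and silyl ethers tolerate.

**Step 21**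
Reactants: 30 fully assembled C30 skeleton with C1 and C3 as TBS ethers and C10 as TMS ether
Product: 31 C1 allylic alcohol of the target (C1, C3, C10, C21 tetraol)
Conditions: TBAF, AcOH, THF, rt
Reagents that add atoms: none
Why: Buffered fluoride removes the two TBS ethers and the tertiary TMS ether in one operation, and the acetic acid buffer suppresses epoxide migration.

**Step 22**
Reactants: 31 C1 allylic alcohol of the target
Product: 32 CNP0161066.1 (target)
Conditions: MnO2, CH2Cl2, rt
Reagents that add atoms: none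
Why: MnO2 oxidises only the allylic primary alcohol to the enal (chemoselective allylic oxidation), leaving the saturated primary, the epoxy-carbinol and the tertiary hydroxyls untouched and the alkene geometry unchanged.

**Compound list**

1 | 4-(tert-butyldimethylsilyloxy)butanal | O=CCCCO[Si](C)(C)C(C)(C)C | starting material
2 | ethyl 2-(triphenylphosphoranylidene)propanoate | CCOC(=O)C(C)=P(c1ccccc1)(c1ccccc1)c1ccccc1 | starting material
3 | ethyl (E)-6-(TBSO)-2-methylhex-2-enoate | CCOC(=O)/C(C)=C/CCCO[Si](C)(C)C(C)(C)C | intermediate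
4 | (E)-7-(TBSO)-1-chloro-3-methylhept-3-en-2-one | ClCC(=O)/C(C)=C/CCCO[Si](C)(C)C(C)(C)C | intermediate
5 | (S,E)-7-(TBSO)-1-chloro-3-methylhept-3-en-2-ol | ClC[C@@H](O)/C(C)=C/CCCO[Si](C)(C)C(C)(C)C | intermediate
6 | ethyl (R,E)-3-[3-(TBSO)propyl]-6-chloro-4-methylhex-4-enoate | CCOC(=O)C[C@@H](CCCO[Si](C)(C)C(C)(C)C)/C(C)=C/CCl | intermediate
7 | allyl (R,E)-3-[3-(TBSO)propyl]-6-chloro-4-methylhex-4-enoate | C=CCOC(=O)C[C@@H](CCCO[Si](C)(C)C(C)(C)C)/C(C)=C/CCl | intermediate
8 | 2-(tert-butyldimethylsilyloxy)-N-methoxy-N-methylacetamide | CON(C)C(=O)CO[Si](C)(C)C(C)(C)C | starting material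
9 | allyl (3R,E)-2-[(TBSO)acetyl]-3-[3-(TBSO)propyl]-6-chloro-4-methylhex-4-enoate, epimers at C2 of the hexenoate | C=CCOC(=O)C(C(=O)CO[Si](C)(C)C(C)(C)C)[C@@H](CCCO[Si](C)(C)C(C)(C)C)/C(C)=C/CCl | intermediate
10 | methyl vinyl ketone (but-3-en-2-one) | CC(=O)C=C | starting material
11 | allyl (E)-2-[(TBSO)acetyl]-3-[3-(TBSO)propyl]-6-chloro-4-methyl-2-(3-oxobutyl)hex-4-enoate, C6 of the target unchanged, epimers at the quaternary carbon | C=CCOC(=O)C(CCC(C)=O)(C(=O)CO[Si](C)(C)C(C)(C)C)[C@@H](CCCO[Si](C)(C)C(C)(C)C)/C(C)=C/CCl | intermediate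
12 | allyl 1-[(TBSO)acetyl]-2-[3-(TBSO)propyl]-3,4-dimethyl-4-(TMSO)-3-vinylcyclohexane-1-carboxylate, ring centres as in the target, one C7 epimer drawn | C=CCOC(=O)[C@]1(C(=O)CO[Si](C)(C)C(C)(C)C)CC[C@](C)(O[Si](C)(C)C)[C@@](C)(C=C)[C@@H]1CCCO[Si](C)(C)C(C)(C)C | intermediate
13 | allyl 1-[1-(TBSO)-2-hydroxypropan-2-yl]-2-[3-(TBSO)propyl]-3,4-dimethyl-4-(TMSO)-3-vinylcyclohexane-1-carboxylate, carbinol methyl on the C8 side | C=CCOC(=O)[C@]1([C@@](O)(CO[Si](C)(C)C(C)(C)C)C)CC[C@](C)(O[Si](C)(C)C)[C@@](C)(C=C)[C@@H]1CCCO[Si](C)(C)C(C)(C)C | intermediate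
14 | 1-[1-(TBSO)-2-hydroxypropan-2-yl]-2-[3-(TBSO)propyl]-3,4-dimethyl-4-(TMSO)-3-vinylcyclohexane-1-carboxylic acid | OC(=O)[C@]1([C@@](O)(CO[Si](C)(C)C(C)(C)C)C)CC[C@](C)(O[Si](C)(C)C)[C@@](C)(C=C)[C@@H]1CCCO[Si](C)(C)C(C)(C)C | intermediate
15 | 3-methyl-3-[(TBSO)methyl]-5-[3-(TBSO)propyl]-6,7-dimethyl-7-(TMSO)-6-vinyl-2-oxaspiro[3.5]nonan-1-one, methyl cis to C8 on the lactone | O=C1O[C@@](C)(CO[Si](C)(C)C(C)(C)C)[C@]12CC[C@](C)(O[Si](C)(C)C)[C@@](C)(C=C)[C@@H]2CCCO[Si](C)(C)C(C)(C)C | intermediate
16 | (Z)-1-[1-(TBSO)propan-2-ylidene]-2-[3-(TBSO)propyl]-3,4-dimethyl-4-(TMSO)-3-vinylcyclohexane, CH2OTBS cis to C6 | C/C(CO[Si](C)(C)C(C)(C)C)=C1\CC[C@](C)(O[Si](C)(C)C)[C@@](C)(C=C)[C@@H]1CCCO[Si](C)(C)C(C)(C)C | intermediate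
17 | ethyl 3-methylbut-2-enoate | CCOC(=O)C=C(C)C | starting material
18 | tert-butyl[(1-ethoxy-3-methylbuta-1,3-dien-1-yl)oxy]dimethylsilane, ketene acetal geometry not defined | C=C(C)C=C(OCC)O[Si](C)(C)C(C)(C)C | intermediate
19 | 3-methylbut-2-enal | CC(C)=CC=O | starting material
20 | ethyl (S,E)-5-hydroxy-3,7-dimethylocta-2,6-dienoate | CCOC(=O)/C=C(\C)C[C@H](O)C=C(C)C | intermediate
21 | ethyl (S,E)-5-(TBSO)-3,7-dimethylocta-2,6-dienoate | CCOC(=O)/C=C(\C)C[C@H](O[Si](C)(C)C(C)(C)C)C=C(C)C | intermediate
22 | (S,E)-5-(TBSO)-3,7-dimethylocta-2,6-dien-1-ol | OC/C=C(\C)C[C@H](O[Si](C)(C)C(C)(C)C)C=C(C)C | intermediate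
23 | (S,E)-1-bromo-5-(TBSO)-3,7-dimethylocta-2,6-diene | BrC/C=C(\C)C[C@H](O[Si](C)(C)C(C)(C)C)C=C(C)C | intermediate
24 | (S,E)-8-(TBSO)-6,10-dimethylundeca-5,9-dien-1-yne | C#CCC/C=C(\C)C[C@H](O[Si](C)(C)C(C)(C)C)C=C(C)C | intermediate
25 | dimethyl[(S,1E,5E)-8-(TBSO)-2,6,10-trimethylundeca-1,5,9-trien-1-yl]alane | C[Al](C)/C=C(\C)CC/C=C(\C)C[C@H](O[Si](C)(C)C(C)(C)C)C=C(C)C | intermediate
26 | (S,1E,5E)-8-(TBSO)-1-iodo-2,6,10-trimethylundeca-1,5,9-triene | I/C=C(\C)CC/C=C(\C)C[C@H](O[Si](C)(C)C(C)(C)C)C=C(C)C | intermediate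
27 | (S,6E,10E)-11-iodo-2,6,10-trimethylundeca-2,6,10-trien-4-ol | I/C=C(\C)CC/C=C(\C)C[C@H](O)C=C(C)C | intermediate
28 | (1S,3E,7E)-1-[(2R)-3,3-dimethyloxiran-2-yl]-8-iodo-3,7-dimethylocta-3,7-dien-1-ol | I/C=C(\C)CC/C=C(\C)C[C@H](O)[C@H]1OC1(C)C | intermediate
29 | B-alkyl-9-borabicyclo[3.3.1]nonane adduct of 16 at the vinyl terminus (C13–B) | C/C(CO[Si](C)(C)C(C)(C)C)=C1\CC[C@](C)(O[Si](C)(C)C)[C@@](C)(CCB2C3CCCC2CCC3)[C@@H]1CCCO[Si](C)(C)C(C)(C)C | intermediate
30 | coupled C30 compound: C1-OTBS, C3-OTBS, C10-OTMS, free C21-OH, 22,23-epoxide, all target stereocentres and alkene geometries | C/C(CO[Si](C)(C)C(C)(C)C)=C1\CC[C@](C)(O[Si](C)(C)C)[C@@](C)(CC/C=C(\C)CC/C=C(\C)C[C@H](O)[C@H]2OC2(C)C)[C@@H]1CCCO[Si](C)(C)C(C)(C)C | intermediate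
31 | C1 allylic alcohol of the target (tetraol) | C/C(CO)=C1\CC[C@](C)(O)[C@@](C)(CC/C=C(\C)CC/C=C(\C)C[C@H](O)[C@H]2OC2(C)C)[C@@H]1CCCO | intermediate
32 | CNP0161066.1 | C/C(C=O)=C1\CC[C@](C)(O)[C@@](C)(CC/C=C(\C)CC/C=C(\C)C[C@H](O)[C@H]2OC2(C)C)[C@@H]1CCCO | target

**Totals**

Total step count: 22. Longest linear sequence: 13 steps (steps 1–10, then 20–22); the chain branch (steps 11–19) joins at step 20.

**Steps most likely to fail**

1. Step 7. The one-pot sequence may fail by aldol closure of the triketo ester before the chromium stage, or by leakage through a boat or Z-allyl transition state that erodes control at C10 and C11. Fallback (stepwise, boron in place of chromium): set out from 9, run the Michael addition alone (Cs2CO3 cat., THF) and isolate 11. Allylic borylation with B2pin2 and Pd2(dba)3 (cat.) in toluene at 50 °C should give the allyl pinacolboronate keto ester F1. Warming F1 in toluene at 80 °C should trigger intramolecular allylboration of the C10 ketone through the same closed chair transition state and give, after aqueous work-up, the tertiary alcohol F2. Silylation of F2 with TMSOTf and 2,6-lutidine comes back to the route at 12.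

2. Step 8. Chelation may be lost, so that the facial selectivity of the methyl addition is poor or reversed, and the hindered ketone may enolise; the geometry of the C2=C7 alkene depends on this step. Fallback (stereoconvergent use of the other carbinol): set out from 12 and separate the carbinol of opposite configuration at the new centre, the epimeric carbinol allyl ester F3. Deallylation with Pd(PPh3)4 and morpholine gives the epimeric hydroxy acid F4. Heating F4 with N,N-dimethylformamide dineopentyl acetal effects anti decarboxylative dehydration, which from this epimer delivers the same Z alkene that syn elimination delivers from 14, and so comes back to the route at 16.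

3. Step 19. Threo selectivity of the directed epoxidation may be insufficient, and the homoallylic C18=C19 alkene may be epoxidised in competition. Fallback (reagent control plus inversion): set out from 27 and oxidise with MnO2 to the enone F5. Reduction with (S)-2-methyl-CBS-oxazaborolidine and BH3·SMe2 should give the (R)-allylic alcohol F6. Sharpless asymmetric epoxidation (Ti(OiPr)4, D-(−)-diisopropyl tartrate, t-BuOOH, −20 °C) in the matched, erythro-selective sense should give the (1R)-epoxy alcohol F7. Mitsunobu inversion at the carbinol with 4-nitrobenzoic acid, PPh3 and DIAD gives the 4-nitrobenzoate F8, and methanolysis (K2CO3, MeOH) comes back to the route at 28.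

**Further compounds**

F1 | step 7 | allyl (E)-2-[(TBSO)acetyl]-3-[3-(TBSO)propyl]-4-methyl-2-(3-oxobutyl)-6-(4,4,5,5-tetramethyl-1,3,2-dioxaborolan-2-yl)hex-4-enoate | C=CCOC(=O)C(CCC(C)=O)(C(=O)CO[Si](C)(C)C(C)(C)C)[C@@H](CCCO[Si](C)(C)C(C)(C)C)/C(C)=C/CB1OC(C)(C)C(C)(C)O1
F2 | step 7 | allyl 1-[(TBSO)acetyl]-2-[3-(TBSO)propyl]-4-hydroxy-3,4-dimethyl-3-vinylcyclohexane-1-carboxylate | C=CCOC(=O)[C@]1(C(=O)CO[Si](C)(C)C(C)(C)C)CC[C@](C)(O)[C@@](C)(C=C)[C@@H]1CCCO[Si](C)(C)C(C)(C)C
F3 | step 8 | carbinol epimer of 13 (methyl on the C6 side) | C=CCOC(=O)[C@]1([C@](O)(CO[Si](C)(C)C(C)(C)C)C)CC[C@](C)(O[Si](C)(C)C)[C@@](C)(C=C)[C@@H]1CCCO[Si](C)(C)C(C)(C)C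
F4 | step 8 | carbinol epimer of 14 | OC(=O)[C@]1([C@](O)(CO[Si](C)(C)C(C)(C)C)C)CC[C@](C)(O[Si](C)(C)C)[C@@](C)(C=C)[C@@H]1CCCO[Si](C)(C)C(C)(C)C
F5 | step 19 | (6E,10E)-11-iodo-2,6,10-trimethylundeca-2,6,10-trien-4-one | I/C=C(\C)CC/C=C(\C)CC(=O)C=C(C)C
F6 | step 19 | (R,6E,10E)-11-iodo-2,6,10-trimethylundeca-2,6,10-trien-4-ol | I/C=C(\C)CC/C=C(\C)C[C@@H](O)C=C(C)C
F7 | step 19 | (1R,3E,7E)-1-[(2R)-3,3-dimethyloxiran-2-yl]-8-iodo-3,7-dimethylocta-3,7-dien-1-ol | I/C=C(\C)CC/C=C(\C)C[C@@H](O)[C@H]1OC1(C)C
F8 | step 19 | (1S,3E,7E)-1-[(2R)-3,3-dimethyloxiran-2-yl]-8-iodo-3,7-dimethylocta-3,7-dien-1-yl 4-nitrobenzoate | I/C=C(\C)CC/C=C(\C)C[C@H](OC(=O)c1ccc(cc1)[N+](=O)[O-])[C@H]1OC1(C)C
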